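Start from the amounts: 0.40 M of free monomer, 2.0 mM of pre-initiator and 0.59 mM of impurity. The choice is whether to stop at 12 h or at 25 h.

the same everywhere: free monomer 0.40 M; pre-initiator 2.0 mM; impurity 0.59 mM
- Friday's: time 12 h
- Tuesday's: time 25 h

    monomer in chains + living end → free monomer + living end, rate k1*[living end] as long as [monomer in chains] is above zero (k1 = 0.12 s⁻¹)
    free monomer + living end → monomer in chains + living end, rate k2*[living end]*[free monomer] (k2 = 0.48 M⁻¹ s⁻¹)
    pre-initiator → initiator (k3 = 1.5 × 10⁻⁵ s⁻¹)
    initiator + impurity → spent initiator (k4 = 3.9 M⁻¹ s⁻¹)
    free monomer + initiator → living end + monomer in chains (k5 = 4.3 × 10⁻⁴ M⁻¹ s⁻¹)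

- the average divides the monomer in chains by the number of chains begun, living and dead together
- run time (Friday's): 12 h

* which of the two ends with the longer chains by the average number of monomer units in a chain (chains begun, living or dead) ("neither" if they lie within 10%) (Friday's / Tuesday's / neither)
* average number of monomer units in a chain (chains begun, living or dead) at the end, Friday's
* average number of monomer units in a chain (chains begun, living or dead) at the end, Tuesday's

Reckon the monomer first. The living ends add and release monomer, and the two steps balance at free monomer 0.250 M, the equilibrium monomer concentration. Call the charge minus that balance the ceiling load 0.150 M.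

Then count chains. At Friday's charge, initiator falls to the impurity faster than it starts chains, with half-lives of 0.084 h against 1.1 h. So treat released initiator as lost until the release equals the impurity, at 6.47 h. After that, chains begun are the release, less the impurity, less the initiator still waiting, taken as release rate over its consumption at the balance monomer. Friday's has released 0.954 mM with 0.146 mM waiting, which leaves 0.218 mM chains. Tuesday's has released 1.48 mM with 0.0723 mM waiting, which leaves 0.819 mM.

The distance from the ceiling shrinks at the propagation constant times the living ends. Replace the rising count by its mean, the end count over 2. Friday's exponent is 1.04, so this reckoning puts 64.7% of the load, 0.0970 M, in chains, and the length at 445. Tuesday's exponent is 13.1, so it puts nearly all of the load in chains, and the length at 183.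

Test the mean. Divided by 2, it gives Friday's 279; multiplied by 2, 602. With its exponent halved, Tuesday's still fills 99.9% of its load. Stop at 12 h for longer chains: by this reckoning the later stop multiplies monomer in chains by 1.55 but chains by 3.76.

The forecast names Friday's, with 500 (430 to 580) and 186 (175 to 198), since “the same monomer is shared among more chains”; my Friday's figure is lower.

The simulation gives Friday's, with 488 against 186. Tuesday's holds 8.08 × 10⁻⁴ M of living ends at 25.0 h, with free monomer at 62.5% of its charge. The ceiling load over those ends gives 186. A neighbour like Tuesday's, charged with 1.6 M of free monomer, has a ceiling load of 1.35 M. Over its 8.08 × 10⁻⁴ M of living ends that gives 1670, and that neighbour ends at 1670.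

The rate constants come from no measurement; the flask was simulated.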